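Ring C is the dihydrobenzofuran that carries the 3,5-dihydroxyphenyl group at C3. Every dihydrobenzofuran is cut at its aryl–oxygen bond (O1–C7a) and at C3–C3a, so that the benzo ring leaves as an aryne and O1–C2–C3 as an enantiopure trans-stilbene oxide. The key step builds ring C in one operation: 5-(benzyloxy)-3-bromobenzyne inserts into the C3–O bond of a (2S,3S)-oxirane, exploiting that C7a and C3a are adjacent arene carbons flanked by a C4 substituent. Bromine steers the aryne and becomes the C4 handle; a para-triflate steers oxirane cleavage. Heck coupling, Shi epoxidation and the same insertion, run twice more, grow rings B and A.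

Key step: step 6

Remark: the three 4-hydroxyphenyl oxygens travel as triflates (OTf) and the seven other phenols as benzyl ethers. Compounds 1, 6, 8, 19 and both enantiomers of the Shi ketone (1,2:4,5-di-O-isopropylidene-β-D-erythro-2,3-hexodiulo-2,6-pyranose and its mirror image) are taken as purchasable. Ring B is the central dihydrobenzofuran; ring A is the one that carries the styryl group.

Remark: in steps 6, 9 and 12 fluoride sets free one and the same aryne 11 from 5; as a single compound it has a single number and a single line in the compound list, and it is shown as an in-flask intermediate at step 6, where it first forms.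

**Route**

Step 1
Reactants: 1 4-(benzyloxy)phenol
Product: 2 4-(benzyloxy)-2,6-dibromophenol
Conditions: NBS (2.05 equiv), i-Pr2NH (cat.), CH2Cl2, 0 °C → rt
Reagents that add atoms: N-bromosuccinimide, O=C1CCC(=O)N1Br
Why: Electrophilic aromatic bromination; the free hydroxyl is the strongest director and its para position is blocked, so amine-mediated ortho-bromination should stop at the 2,6-dibromide.

Step 2
Reactants: 2 4-(benzyloxy)-2,6-dibromophenol
Product: 5 4-(benzyloxy)-2-bromo-6-(trimethylsilyl)phenyl trifluoromethanesulfonate, via silyl ether 3 (not isolated), via lithium phenolate 4 (not isolated)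
Conditions: (Me3Si)2NH, THF, 70 °C, evaporate; n-BuLi (1.05 equiv), THF, −78 °C; then Tf2O, −78 °C → rt
Reagents that add atoms: hexamethyldisilazane, C[Si](C)(C)N[Si](C)(C)C; trifluoromethanesulfonic anhydride, O=S(=O)(OS(=O)(=O)C(F)(F)F)C(F)(F)F
Why: O-silylation, bromine–lithium exchange and anionic retro-Brook (1,3 O→C silyl) rearrangement put SiMe3 ortho to the phenoxide, which is triflated in the same flask; the symmetric dibromide makes the exchange site unambiguous.

Step 3
Reactants: 6 4-formylphenyl trifluoromethanesulfonate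
Product: 7 4-ethenylphenyl trifluoromethanesulfonate
Conditions: Ph3PCH3Br, NaN(SiMe3)2, THF, 0 °C; then 6, −78 °C → rt
Reagents that add atoms: methyltriphenylphosphonium bromide, C[P+](c1ccccc1)(c1ccccc1)c1ccccc1.[Br-]
Why: Wittig methylenation with the non-stabilised ylide; the aryl triflate should be inert to the ylide at low temperature.

Step 4
Reactants: 8 1,3-bis(benzyloxy)-5-bromobenzene; 7 4-ethenylphenyl trifluoromethanesulfonate
Product: 9 4-[(E)-2-[3,5-bis(benzyloxy)phenyl]ethenyl]phenyl trifluoromethanesulfonate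
Conditions: Pd2(dba)3 (1.5 mol%), P(t-Bu)3·HBF4 (6 mol%), Cy2NMe, 1,4-dioxane, 70 °C
Reagents that add atoms: none
Why: Mizoroki–Heck reaction; zerovalent palladium bearing P(t-Bu)3 adds to C–Br much faster than to C–OTf, and syn β-hydride elimination should give the (E)-stilbene.

Step 5
Reactants: 9 4-[(E)-2-[3,5-bis(benzyloxy)phenyl]ethenyl]phenyl trifluoromethanesulfonate
Product: 10 4-[(2S,3S)-3-[3,5-bis(benzyloxy)phenyl]oxiran-2-yl]phenyl trifluoromethanesulfonate
Conditions: ent-Shi ketone (enantiomer of the D-fructose-derived ketone, 30 mol%), Oxone (2KHSO5·KHSO4·K2SO4), K2CO3, Bu4NHSO4, MeCN/CH2(OMe)2, aq Na2B4O7/Na2EDTA buffer, 0 °C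
Reagents that add atoms: potassium peroxymonosulfate (from Oxone), [K+].[O-]S(=O)(=O)OO
Why: Shi epoxidation; the chiral dioxirane transfers oxygen through a spiro transition state, the enantiomeric ketone should set both oxirane carbons as (S,S), and the triflate makes the epoxide robust toward ring opening.

Step 6
Reactants: 10 4-[(2S,3S)-3-[3,5-bis(benzyloxy)phenyl]oxiran-2-yl]phenyl trifluoromethanesulfonate; 5 4-(benzyloxy)-2-bromo-6-(trimethylsilyl)phenyl trifluoromethanesulfonate
Product: 12 4-[(2R,3R)-6-(benzyloxy)-3-[3,5-bis(benzyloxy)phenyl]-4-bromo-2,3-dihydro-1-benzofuran-2-yl]phenyl trifluoromethanesulfonate, via 5-(benzyloxy)-3-bromobenzyne 11 (not isolated)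
Conditions: 5 (1.8 equiv), CsF (4 equiv), MeCN/toluene (3:1), rt → 40 °C
Reagents that add atoms: none
Why: Aryne σ-insertion into the benzylic C–O bond of an aryl oxirane (formal [3+2] annulation): fluoride unmasks aryne 11, the oxirane oxygen of 10 adds to the aryne carbon remote from C–Br (O1–C7a) to give an ortho-bromoaryl anion/O-aryloxiranium zwitterion, the C3–O bond opens and the aryl anion collapses onto the benzylic carbon (C3–C3a), so ring C closes as a five-membered ring by anion–cation recombination, an expansion of the oxirane by the two aryne carbons and not a concerted 5-endo-tet displacement. The closest known reaction is the insertion of arynes into a C–O bond of styrene oxide, which gives 2,3-dihydrobenzofurans. C2 keeps its configuration because its C–O bond is never broken, and C3 is set by C2 because recombination on the face that places the two aryl groups trans (frontside return or a relaxed benzylic cation) is favoured, so (2S,3S)-10 should give (2R,3R)-12 (same arrangement in space; the descriptors change only with the ligand ranking). Aryne regioselectivity is needed and is secured by the inductive effect of bromine (attack at the distal carbon, carbanion next to C–Br), which also places Br at C4 as the later handle. Oxirane regioselectivity is needed and is secured by the para-triflate (σp about +0.5), which disfavours positive charge at C2 relative to the 3,5-bis(benzyloxy)benzylic C3. Ring closure must outrun bromide loss from the ortho-bromoaryl anion, which the highly electrophilic oxiranium held next to it should ensure.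

Step 7
Reactants: 12 ring C bromide; 7 4-ethenylphenyl trifluoromethanesulfonate
Product: 13 ring C (E)-stilbene bis(triflate)
Conditions: Pd2(dba)3 (2.5 mol%), P(t-Bu)3·HBF4 (10 mol%), Cy2NMe, 1,4-dioxane, 90 °C
Reagents that add atoms: none
Why: Mizoroki–Heck reaction at the C4 bromide, again bromide-selective over the aryl triflates with P(t-Bu)3-ligated zerovalent palladium, giving the (E)-alkene.

Step 8
Reactants: 13 ring C (E)-stilbene bis(triflate)
Product: 14 ring C (2R,3R)-oxirane bis(triflate)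
Conditions: D-fructose-derived Shi ketone (30–50 mol%), Oxone (2KHSO5·KHSO4·K2SO4), K2CO3, Bu4NHSO4, MeCN/CH2(OMe)2, aq Na2B4O7/Na2EDTA buffer, 0 °C
Reagents that add atoms: potassium peroxymonosulfate (from Oxone), [K+].[O-]S(=O)(=O)OO
Why: Shi epoxidation; catalyst control through the spiro transition state should set both new centres as (R,R), independent of the remote ring C stereocentres.

Step 9
Reactants: 14 ring C (2R,3R)-oxirane bis(triflate); 5 4-(benzyloxy)-2-bromo-6-(trimethylsilyl)phenyl trifluoromethanesulfonate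
Product: 15 ring B bromide (rings B and C)
Conditions: 5 (2.5 equiv), CsF (5 equiv), MeCN/toluene (2:1), rt → 40 °C
Reagents that add atoms: none
Why: Same aryne insertion into an aryl oxirane C–O bond as in step 6, with aryne 11 set free from 5 by fluoride as there; cleavage at the benzofuranyl-substituted carbon (ortho-alkyl donor against para-triflate) and spatial retention at both carbons should give the (2S,3S)-trans ring B with Br at its C4.

Step 10
Reactants: 15 ring B bromide; 7 4-ethenylphenyl trifluoromethanesulfonate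
Product: 16 ring B (E)-stilbene tris(triflate)
Conditions: Pd2(dba)3 (2.5 mol%), P(t-Bu)3·HBF4 (10 mol%), Cy2NMe, 1,4-dioxane, 90 °C
Reagents that add atoms: none
Why: Bromide-selective Mizoroki–Heck reaction as in step 7, giving the (E)-alkene.

Step 11
Reactants: 16 ring B (E)-stilbene tris(triflate)
Product: 17 ring B (2S,3S)-oxirane tris(triflate)
Conditions: ent-Shi ketone (50 mol%), Oxone (2KHSO5·KHSO4·K2SO4), K2CO3, Bu4NHSO4, MeCN/CH2(OMe)2, aq Na2B4O7/Na2EDTA buffer, 0 °C
Reagents that add atoms: potassium peroxymonosulfate (from Oxone), [K+].[O-]S(=O)(=O)OO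
Why: Shi epoxidation of the only alkene; the enantiomeric ketone should set both new centres as (S,S) under catalyst control.

Step 12
Reactants: 17 ring B (2S,3S)-oxirane tris(triflate); 5 4-(benzyloxy)-2-bromo-6-(trimethylsilyl)phenyl trifluoromethanesulfonate
Product: 18 ring A bromide (rings A, B and C)
Conditions: 5 (3 equiv), CsF (6 equiv), MeCN/toluene (2:1), rt → 40 °C
Reagents that add atoms: none
Why: Third aryne insertion into an aryl oxirane C–O bond, again by aryne 11 set free from 5 and under the same bromine and triflate control; spatial retention at both oxirane carbons should give the (2R,3R)-trans ring A.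

Step 13
Reactants: 19 3,4-bis(benzyloxy)benzaldehyde
Product: 20 1,2-bis(benzyloxy)-4-ethenylbenzene
Conditions: Ph3PCH3Br, NaN(SiMe3)2, THF, 0 °C → rt
Reagents that add atoms: methyltriphenylphosphonium bromide, C[P+](c1ccccc1)(c1ccccc1)c1ccccc1.[Br-]
Why: Wittig methylenation of an aromatic aldehyde.

Step 14
Reactants: 18 ring A bromide; 20 1,2-bis(benzyloxy)-4-ethenylbenzene
Product: 21 heptabenzyl ether tris(triflate) of the target
Conditions: Pd2(dba)3 (5 mol%), P(t-Bu)3·HBF4 (20 mol%), Cy2NMe, 1,4-dioxane, 90 °C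
Reagents that add atoms: none
Why: Bromide-selective Mizoroki–Heck reaction installs the (E)-3,4-bis(benzyloxy)styryl arm at C4 of ring A.

Step 15
Reactants: 21 heptabenzyl ether tris(triflate) of the target
Product: 22 tris(triflate) of the target
Conditions: BCl3 (excess), C6HMe5 (excess), CH2Cl2, −78 °C; MeOH quench
Reagents that add atoms: none
Why: Lewis-acid debenzylation with pentamethylbenzene as a non-basic benzyl cation scavenger; the three para-triflates should keep the benzylic C2–O1 bonds of rings A, B and C from ionising, so no stereocentre is touched.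

Step 16
Reactants: 22 tris(triflate) of the target
Product: 23 target compound CNP0099535.1
Conditions: Et4NOH (aq, excess), degassed 1,4-dioxane, Ar, rt; then AcOH
Reagents that add atoms: none
Why: Hydroxide attacks sulfur of the aryl triflates (S–O cleavage, sulfonate ester hydrolysis), freeing the three 4-hydroxyphenyl groups without touching carbon stereocentres.

**Compound list**

1 | 4-(benzyloxy)phenol | Oc1ccc(OCc2ccccc2)cc1 | starting material
2 | 4-(benzyloxy)-2,6-dibromophenol | Oc1c(Br)cc(OCc2ccccc2)cc1Br | intermediate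
3 | [4-(benzyloxy)-2,6-dibromophenoxy]trimethylsilane | C[Si](C)(C)Oc1c(Br)cc(OCc2ccccc2)cc1Br | intermediate
4 | lithium 4-(benzyloxy)-2-bromo-6-(trimethylsilyl)phenolate | [Li+].[O-]c1c(Br)cc(OCc2ccccc2)cc1[Si](C)(C)C | intermediate
5 | 4-(benzyloxy)-2-bromo-6-(trimethylsilyl)phenyl trifluoromethanesulfonate | C[Si](C)(C)c1cc(OCc2ccccc2)cc(Br)c1OS(=O)(=O)C(F)(F)F | intermediate
6 | 4-formylphenyl trifluoromethanesulfonate | O=Cc1ccc(OS(=O)(=O)C(F)(F)F)cc1 | starting material
7 | 4-ethenylphenyl trifluoromethanesulfonate | C=Cc1ccc(OS(=O)(=O)C(F)(F)F)cc1 | intermediate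
8 | 1,3-bis(benzyloxy)-5-bromobenzene | Brc1cc(OCc2ccccc2)cc(OCc2ccccc2)c1 | starting material
9 | 4-[(E)-2-[3,5-bis(benzyloxy)phenyl]ethenyl]phenyl trifluoromethanesulfonate | FC(F)(F)S(=O)(=O)Oc1ccc(/C=C/c2cc(OCc3ccccc3)cc(OCc3ccccc3)c2)cc1 | intermediate
10 | 4-[(2S,3S)-3-[3,5-bis(benzyloxy)phenyl]oxiran-2-yl]phenyl trifluoromethanesulfonate | FC(F)(F)S(=O)(=O)Oc1ccc([C@@H]2O[C@H]2c2cc(OCc3ccccc3)cc(OCc3ccccc3)c2)cc1 | intermediate
11 | 5-(benzyloxy)-3-bromobenzyne (5-(benzyloxy)-3-bromo-1,2-didehydrobenzene) | BrC1=CC(OCc2ccccc2)=CC#C1 | intermediate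
12 | 4-[(2R,3R)-6-(benzyloxy)-3-[3,5-bis(benzyloxy)phenyl]-4-bromo-2,3-dihydro-1-benzofuran-2-yl]phenyl trifluoromethanesulfonate (ring C bromide) | Brc1cc(OCc2ccccc2)cc2c1[C@@H](c1cc(OCc3ccccc3)cc(OCc3ccccc3)c1)[C@H](c1ccc(OS(=O)(=O)C(F)(F)F)cc1)O2 | intermediate
13 | 4-[(E)-2-{(2R,3R)-6-(benzyloxy)-3-[3,5-bis(benzyloxy)phenyl]-2-[4-(trifluoromethanesulfonyloxy)phenyl]-2,3-dihydro-1-benzofuran-4-yl}ethenyl]phenyl trifluoromethanesulfonate | FC(F)(F)S(=O)(=O)Oc1ccc(/C=C/c2cc(OCc3ccccc3)cc3c2[C@@H](c2cc(OCc4ccccc4)cc(OCc4ccccc4)c2)[C@H](c2ccc(OS(=O)(=O)C(F)(F)F)cc2)O3)cc1 | intermediate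
14 | 4-[(2R,3R)-3-{(2R,3R)-6-(benzyloxy)-3-[3,5-bis(benzyloxy)phenyl]-2-[4-(trifluoromethanesulfonyloxy)phenyl]-2,3-dihydro-1-benzofuran-4-yl}oxiran-2-yl]phenyl trifluoromethanesulfonate | FC(F)(F)S(=O)(=O)Oc1ccc([C@H]2O[C@@H]2c2cc(OCc3ccccc3)cc3c2[C@@H](c2cc(OCc4ccccc4)cc(OCc4ccccc4)c2)[C@H](c2ccc(OS(=O)(=O)C(F)(F)F)cc2)O3)cc1 | intermediate
15 | ring B bromide: (2S,3S)-6-(benzyloxy)-4-bromo-2-[4-(trifluoromethanesulfonyloxy)phenyl]-2,3-dihydro-1-benzofuran whose C3 is bonded to C4 of the (2R,3R) ring C unit of 12 | FC(F)(F)S(=O)(=O)Oc1ccc([C@H]2Oc3cc(OCc4ccccc4)cc(Br)c3[C@@H]2c2cc(OCc3ccccc3)cc3c2[C@@H](c2cc(OCc4ccccc4)cc(OCc4ccccc4)c2)[C@H](c2ccc(OS(=O)(=O)C(F)(F)F)cc2)O3)cc1 | intermediate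
16 | 15 with Br at C4 of ring B replaced by (E)-2-[4-(trifluoromethanesulfonyloxy)phenyl]ethenyl | FC(F)(F)S(=O)(=O)Oc1ccc([C@H]2Oc3cc(OCc4ccccc4)cc(/C=C/c4ccc(OS(=O)(=O)C(F)(F)F)cc4)c3[C@@H]2c2cc(OCc3ccccc3)cc3c2[C@@H](c2cc(OCc4ccccc4)cc(OCc4ccccc4)c2)[C@H](c2ccc(OS(=O)(=O)C(F)(F)F)cc2)O3)cc1 | intermediate
17 | 16 with the alkene as a (2S,3S)-trans-oxirane (oxirane C2 on the 4-(triflyloxy)phenyl ring, C3 on C4 of ring B) | FC(F)(F)S(=O)(=O)Oc1ccc([C@H]2Oc3cc(OCc4ccccc4)cc([C@@H]4O[C@H]4c4ccc(OS(=O)(=O)C(F)(F)F)cc4)c3[C@@H]2c2cc(OCc3ccccc3)cc3c2[C@@H](c2cc(OCc4ccccc4)cc(OCc4ccccc4)c2)[C@H](c2ccc(OS(=O)(=O)C(F)(F)F)cc2)O3)cc1 | intermediate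
18 | ring A bromide: (2R,3R)-6-(benzyloxy)-4-bromo-2-[4-(trifluoromethanesulfonyloxy)phenyl]-2,3-dihydro-1-benzofuran whose C3 is bonded to C4 of ring B of the ring B–ring C unit of 15 | FC(F)(F)S(=O)(=O)Oc1ccc([C@H]2Oc3cc(OCc4ccccc4)cc([C@@H]4c5c(Br)cc(OCc6ccccc6)cc5O[C@H]4c4ccc(OS(=O)(=O)C(F)(F)F)cc4)c3[C@@H]2c2cc(OCc3ccccc3)cc3c2[C@@H](c2cc(OCc4ccccc4)cc(OCc4ccccc4)c2)[C@H](c2ccc(OS(=O)(=O)C(F)(F)F)cc2)O3)cc1 | intermediate
19 | 3,4-bis(benzyloxy)benzaldehyde | O=Cc1ccc(OCc2ccccc2)c(OCc2ccccc2)c1 | starting material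
20 | 1,2-bis(benzyloxy)-4-ethenylbenzene | C=Cc1ccc(OCc2ccccc2)c(OCc2ccccc2)c1 | intermediate
21 | 18 with Br at C4 of ring A replaced by (E)-2-[3,4-bis(benzyloxy)phenyl]ethenyl (heptabenzyl ether tris(triflate) of the target) | FC(F)(F)S(=O)(=O)Oc1ccc([C@H]2Oc3cc(OCc4ccccc4)cc([C@@H]4c5c(/C=C/c6ccc(OCc7ccccc7)c(OCc7ccccc7)c6)cc(OCc6ccccc6)cc5O[C@H]4c4ccc(OS(=O)(=O)C(F)(F)F)cc4)c3[C@@H]2c2cc(OCc3ccccc3)cc3c2[C@@H](c2cc(OCc4ccccc4)cc(OCc4ccccc4)c2)[C@H](c2ccc(OS(=O)(=O)C(F)(F)F)cc2)O3)cc1 | intermediate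
22 | target with its three 4-hydroxyphenyl oxygens as triflates and the seven other hydroxyls free | FC(F)(F)S(=O)(=O)Oc1ccc([C@H]2Oc3cc(O)cc([C@@H]4c5c(/C=C/c6ccc(O)c(O)c6)cc(O)cc5O[C@H]4c4ccc(OS(=O)(=O)C(F)(F)F)cc4)c3[C@@H]2c2cc(O)cc3c2[C@@H](c2cc(O)cc(O)c2)[C@H](c2ccc(OS(=O)(=O)C(F)(F)F)cc2)O3)cc1 | intermediate
23 | CNP0099535.1: ring A (2R,3R), ring B (2S,3S), ring C (2R,3R), all trans, (E)-3,4-dihydroxystyryl at C4 of ring A | Oc1ccc([C@H]2Oc3cc(O)cc([C@@H]4c5c(/C=C/c6ccc(O)c(O)c6)cc(O)cc5O[C@H]4c4ccc(O)cc4)c3[C@@H]2c2cc(O)cc3c2[C@@H](c2cc(O)cc(O)c2)[C@H](c2ccc(O)cc2)O3)cc1 | target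

**Step count**

Total steps: 16. Longest linear sequence: 13 steps (steps 3–12, then 14–16, from 6).

**Steps most likely to fail**

1. Step 6. The ortho-bromoaryl anion may expel bromide before it closes the ring, or the oxiranium may open toward the triflate-bearing carbon or undergo a hydride shift (Meinwald-type rearrangement) instead of C–C bond formation. The fallback sets out from 9 and comes back at 12, with O1 on the arene from the start and the two ring bonds made in separate steps. Stilbene 9 is epoxidised with the D-fructose-derived Shi ketone to 4-[(2R,3R)-3-[3,5-bis(benzyloxy)phenyl]oxiran-2-yl]phenyl trifluoromethanesulfonate F1, the enantiomer of 10. Friedel–Crafts alkylation of 5-bromoresorcinol (excess; hexafluoroisopropanol or cat. BF3·OEt2, low temperature) at the 3,5-bis(benzyloxy)benzylic carbon, with inversion, should give 4-[(1S,2R)-2-[3,5-bis(benzyloxy)phenyl]-2-(2-bromo-4,6-dihydroxyphenyl)-1-hydroxyethyl]phenyl trifluoromethanesulfonate F2; the regioisomer from attack between the two hydroxyls would be removed by chromatography. Mitsunobu cycloetherification (PPh3, DIAD, dilute THF) through the ortho hydroxyl, with inversion at the carbinol carbon, should close 4-[(2R,3R)-3-[3,5-bis(benzyloxy)phenyl]-4-bromo-6-hydroxy-2,3-dihydro-1-benzofuran-2-yl]phenyl trifluoromethanesulfonate F3. Benzylation (BnBr, K2CO3, DMF) returns 12; the double inversion leads to the same (2R,3R)-trans compound.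

2. Step 12 (the same insertion at its most congested stage; step 9 shares the risk to a lesser degree). Ring closure of the zwitterion may be slowed by the bulk around the oxiranium of 17 until bromide loss from the aryl anion competes, and the hindered bromide 18 may then resist the last Heck coupling. The fallback sets out from 5 and 20 and comes back at 21, with the styryl arm installed before the aryne is made. Bromide-selective Heck coupling of 5 with 20 (Pd2(dba)3, P(t-Bu)3·HBF4, Cy2NMe) should give 4-(benzyloxy)-2-[(E)-2-[3,4-bis(benzyloxy)phenyl]ethenyl]-6-(trimethylsilyl)phenyl trifluoromethanesulfonate F4. CsF then releases 5-(benzyloxy)-3-[(E)-2-[3,4-bis(benzyloxy)phenyl]ethenyl]benzyne F5 (not isolated), which has no leaving group next to the carbanion, and its insertion into 17 should give 21 directly, so that 18 and step 14 are bypassed. Regiocontrol of the aryne then rests on the size of the styryl group.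

3. Step 16. The polyphenolate formed under hydroxide, above all the catecholate, may autoxidise during triflate cleavage. The fallback sets out from 21 and comes back at 23 by reversing the order of the last two operations. Et4NOH in dioxane cleaves the three triflates of 21 while all other phenols are still benzyl ethers, giving the tris(4-hydroxyphenyl) heptabenzyl ether F6. BCl3/C6HMe5 in CH2Cl2 at −78 °C then removes the seven benzyl groups to give 23, at the price of less protection of the C2–O1 bonds against acid.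

Further compounds
F1 | step 6 | 4-[(2R,3R)-3-[3,5-bis(benzyloxy)phenyl]oxiran-2-yl]phenyl trifluoromethanesulfonate | FC(F)(F)S(=O)(=O)Oc1ccc([C@H]2O[C@@H]2c2cc(OCc3ccccc3)cc(OCc3ccccc3)c2)cc1
F2 | step 6 | 4-[(1S,2R)-2-[3,5-bis(benzyloxy)phenyl]-2-(2-bromo-4,6-dihydroxyphenyl)-1-hydroxyethyl]phenyl trifluoromethanesulfonate | FC(F)(F)S(=O)(=O)Oc1ccc([C@@H](O)[C@H](c2cc(OCc3ccccc3)cc(OCc3ccccc3)c2)c2c(O)cc(O)cc2Br)cc1
F3 | step 6 | 4-[(2R,3R)-3-[3,5-bis(benzyloxy)phenyl]-4-bromo-6-hydroxy-2,3-dihydro-1-benzofuran-2-yl]phenyl trifluoromethanesulfonate | Brc1cc(O)cc2c1[C@@H](c1cc(OCc3ccccc3)cc(OCc3ccccc3)c1)[C@H](c1ccc(OS(=O)(=O)C(F)(F)F)cc1)O2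
F4 | step 12 | 4-(benzyloxy)-2-[(E)-2-[3,4-bis(benzyloxy)phenyl]ethenyl]-6-(trimethylsilyl)phenyl trifluoromethanesulfonate | C[Si](C)(C)c1cc(OCc2ccccc2)cc(/C=C/c2ccc(OCc3ccccc3)c(OCc3ccccc3)c2)c1OS(=O)(=O)C(F)(F)F
F5 | step 12 | 5-(benzyloxy)-3-[(E)-2-[3,4-bis(benzyloxy)phenyl]ethenyl]benzyne | O(Cc1ccccc1)C1=CC#CC(/C=C/c2ccc(OCc3ccccc3)c(OCc3ccccc3)c2)=C1
F6 | step 16 | heptabenzyl ether of the target with the three 4-hydroxyphenyl groups free | Oc1ccc([C@H]2Oc3cc(OCc4ccccc4)cc([C@@H]4c5c(/C=C/c6ccc(OCc7ccccc7)c(OCc7ccccc7)c6)cc(OCc6ccccc6)cc5O[C@H]4c4ccc(O)cc4)c3[C@@H]2c2cc(OCc3ccccc3)cc3c2[C@@H](c2cc(OCc4ccccc4)cc(OCc4ccccc4)c2)[C@H](c2ccc(O)cc2)O3)cc1
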